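The cyclohexenone ring is cut at C5'–C6' and C2'–C1' into a five-carbon 2-silyloxypentadiene and a butenolide. The feature exploited is the cis relation between side-chain carbon C5 on C1' and the CH2O carbon on quaternary C6': both are tied into a γ-lactone ring that the target lacks. One suprafacial Diels–Alder reaction then closes the six-membered ring, builds C6' and fixes C1'/C6' as a cis ring fusion. A menthyl acetal on the future CH2O carbon, a temporary stereocentre, blocks one face of the precursor. The silyl enol ether born in the cycloaddition masks the C4' enone until the CH2OH group is acylated; the lactone is later opened by olefination.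

Key step: step 3

Numbering and assumption: ring atoms are C1' (carbinol carbon), C2' (methyl-bearing carbon), C3', C4' (carbonyl carbon), C5' (CH2) and C6' (quaternary carbon). The side chain runs from C1 (CO2H) to C5 (bound to C1'). TIPS = triisopropylsilyl, Bpin = pinacolboryl. The endo cycloadduct is drawn throughout. Its C2' epimer would follow the same steps and converge when C2' becomes trigonal in the enone-forming step.

Step 1
Reactants: 1 5-hydroxy-4-methylfuran-2(5H)-one; 2 (1R,2S,5R)-menthol
Product: 3 (5R)-4-methyl-5-[(1R,2S,5R)-menthyloxy]furan-2(5H)-one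
Conditions: p-TsOH (cat.), toluene, reflux with azeotropic removal of water; crystallisation of the (5R)-epimer from hexane, mother liquor re-equilibrated with acid
Reagents that add atoms: none
Why: Acid-catalysed acetalisation of the cyclic hemiacetal gives both acetal epimers, and because these interconvert under acid, the (5R)-epimer should be harvested by crystallisation with recycling, which sets the temporary stereocentre.

Step 2
Reactants: 4 (E)-pent-3-en-2-one
Product: 5 (E)-2-(triisopropylsilyloxy)penta-1,3-diene
Conditions: TIPSOTf, Et3N, CH2Cl2, 0 °C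
Reagents that add atoms: triisopropylsilyl trifluoromethanesulfonate, CC(C)[Si](OS(=O)(=O)C(F)(F)F)(C(C)C)C(C)C
Why: Soft enolisation of the enone at its acetyl CH3 group with silyl triflate and amine gives the cross-conjugated 2-silyloxydiene with the E alkene retained.

Step 3
Reactants: 3 (5R)-4-methyl-5-[(1R,2S,5R)-menthyloxy]furan-2(5H)-one; 5 (E)-2-(triisopropylsilyloxy)penta-1,3-diene
Product: 6 cis-fused cycloadduct (3R,3aR,7S,7aS)-3-[(1R,2S,5R)-menthyloxy]-3a,7-dimethyl-5-(triisopropylsilyloxy)-3a,4,7,7a-tetrahydroisobenzofuran-1(3H)-one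
Conditions: toluene (3 M), BHT (cat.), sealed tube, 150 °C
Reagents that add atoms: none
Why: This is a concerted, asynchronous, normal-electron-demand Diels–Alder reaction in which the HOMO of 5 (largest coefficient at its CH2 terminus, reinforced by the terminal methyl group) meets the LUMO of 3 (largest coefficient at the methyl-bearing β-carbon), so CH2 (C5') bonds to C6' and CH(CH3) (C2') bonds to C1' in the ortho/para orientation. The closest known reaction types are the thermal cycloadditions of 5-alkoxyfuran-2(5H)-ones with 2-silyloxy-1,3-dienes and of β-methylbutenolides with butadienes. The six-membered carbocycle is closed by intermolecular suprafacial [4+2] addition across the ring alkene of 3, which can only give the cis-fused bicycle, so H on C1' and CH3 on C6' lie on one face and C5 and the acetal carbon on the other. The absolute configuration at C6' and C1' is controlled by the (5R)-menthyloxy group next to the reacting β-carbon, which sends 5 to the opposite face, while C2' follows from the endo transition state and is erased in step 10. The step needs regio- and face selectivity, secured by the matched polarisation and the acetal stereocentre, and enough reactivity at a β,β-disubstituted acceptor, which is why an electron-rich diene, high concentration and heat are used. The silyl enol ether is formed regiospecifically between C3' and C4'.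

Step 4
Reactants: 6 cis-fused cycloadduct
Product: 9 (3aR,7S,7aS)-3a,7-dimethyl-5-(triisopropylsilyloxy)-3a,4,7,7a-tetrahydroisobenzofuran-1(3H)-one, via formyl methyl ester 7 (not isolated), via hydroxy methyl ester 8 (not isolated)
Conditions: NaBH4, NaOMe (cat.), MeOH–THF, 0 to 25 °C
Reagents that add atoms: none
Why: Reductive removal of the acetal auxiliary: methoxide opens the pseudo-ester with loss of menthol, NaBH4 reduces the non-enolisable aldehyde and the alkoxide relactonises, while C1', C2', C6' and the silyl enol ether are not touched.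

Step 5
Reactants: 9 cis-fused lactone
Product: 11 (3aS,7S,7aR)-7a-hydroxy-3a,7-dimethyl-5-(triisopropylsilyloxy)-3a,4,7,7a-tetrahydroisobenzofuran-1(3H)-one, via potassium enolate 10 (not isolated)
Conditions: KN(SiMe3)2, THF, −78 °C; 2-(phenylsulfonyl)-3-phenyloxaziridine, −78 °C; AcOH
Reagents that add atoms: 2-(phenylsulfonyl)-3-phenyloxaziridine, O=S(=O)(c1ccccc1)N1OC1c1ccccc1
Why: Oxaziridine hydroxylation of a lactone enolate: C1' is a ring-fusion carbon, so oxygen should arrive on the face that carries the C6' methyl group and keeps the bicycle cis-fused (the other face is also screened by the C2' methyl group), which sets C1' with OH cis to CH3 as in the target.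

Step 6
Reactants: 11 α-hydroxy lactone
Product: 12 lactol (3aS,7S,7aR)-3a,7-dimethyl-5-(triisopropylsilyloxy)-1,3,3a,4,7,7a-hexahydroisobenzofuran-1,7a-diol (anomer mixture)
Conditions: i-Bu2AlH (2.4 equiv), CH2Cl2, −78 °C; aq. potassium sodium tartrate
Reagents that add atoms: none
Why: Partial reduction of a γ-lactone to the lactol, whose tetrahedral aluminium alkoxide is stable at −78 °C; one equivalent is consumed by the tertiary OH and no stereocentre of the target is touched.

Step 7
Reactants: 12 lactol
Product: 14 (1R,2S,6S)-6-(hydroxymethyl)-2,6-dimethyl-1-[(E)-2-(pinacolboryl)ethenyl]-4-(triisopropylsilyloxy)cyclohex-3-en-1-ol, via open hydroxy aldehyde 13 (not isolated)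
Conditions: CrCl2 (8 equiv), LiI (4 equiv), Cl2CHBpin (2 equiv), THF, 25 °C
Reagents that add atoms: 2-(dichloromethyl)-4,4,5,5-tetramethyl-1,3,2-dioxaborolane, ClC(Cl)B1OC(C)(C)C(C)(C)O1
Why: Takai–Utimoto olefination: the geminal dichromium reagent drains the small share of open aldehyde, the bulky C1' substituent enforces the E alkene, the neutral conditions spare the α-hydroxy aldehyde and the silyl enol ether, and opening of the lactol frees the CH2OH group.

Step 8
Reactants: 15 dimethyl 3-hydroxy-3-methylpentanedioate
Product: 16 (S)-3-hydroxy-5-methoxy-3-methyl-5-oxopentanoic acid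
Conditions: pig liver esterase, phosphate buffer pH 7.5, NaOH (pH-stat), 25 °C; HCl to pH 2
Reagents that add atoms: water, O
Why: Enzymatic desymmetrisation of a prochiral diester: the esterase should hydrolyse one enantiotopic ester group and give the (S)-half-ester, which sets the carbinol stereocentre of the glutarate unit.

Step 9
Reactants: 14 vinylboronate diol; 16 (S)-half-ester
Product: 17 glutarate ester of 14 at the CH2OH group, (3R) in the glutarate and (1R,2S,6S) in the ring
Conditions: EDC·HCl, DMAP, CH2Cl2, 0 to 25 °C
Reagents that add atoms: none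
Why: Steglich esterification acylates only the primary CH2OH group because both tertiary alcohols are too hindered, and the glutarate centre is untouched (its descriptor changes from S to R by priority only).

Step 10
Reactants: 17 silyl enol ether glutarate
Product: 18 enone vinylboronate, (3R) in the glutarate and (1R,6S) in the ring
Conditions: DDQ (1.3 equiv), 2,6-lutidine, CH2Cl2, 0 to 25 °C
Reagents that add atoms: none
Why: DDQ dehydrogenation of a silyl enol ether (hydride abstraction from the allylic C2'–H, then loss of silyl) can only give the C2'=C3' enone because C6' bears no hydrogen, and with the CH2OH group already acylated no intramolecular oxa-Michael addition to the new enone is possible.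

Step 11
Reactants: 19 but-2-ynoic acid
Product: 20 (Z)-3-iodobut-2-enoic acid
Conditions: NaI, AcOH, 110 °C
Reagents that add atoms: sodium iodide, [Na+].[I-]
Why: Anti hydroiodination of an alkynoic acid (conjugate addition of iodide, then protonation) should give the Z isomer with I and CO2H cis.

Step 12
Reactants: 18 enone vinylboronate; 20 (Z)-3-iodobut-2-enoic acid
Product: 21 target CNP0274837.1
Conditions: PdCl2(dppf) (5 mol%), K3PO4 (3 equiv), THF–H2O, 25 °C, exclusion of light; work-up at pH 4
Reagents that add atoms: none
Why: Suzuki–Miyaura coupling proceeds with retention at both alkenyl partners, so the E boronate and the Z iodide give the (2Z,4E)-dienoic acid directly, the free carboxylate needs no protecting group, and phosphate base at room temperature should leave both esters intact.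

Compound list
1 | 5-hydroxy-4-methylfuran-2(5H)-one (racemic hemiacetal) | CC1=CC(=O)OC1O | starting material
2 | (1R,2S,5R)-menthol | C[C@@H]1CC[C@H]([C@@H](C1)O)C(C)C | starting material
3 | (5R)-4-methyl-5-[(1R,2S,5R)-menthyloxy]furan-2(5H)-one | CC1=CC(=O)O[C@H]1O[C@@H]2C[C@H](C)CC[C@H]2C(C)C | intermediate
4 | (E)-pent-3-en-2-one | C/C=C/C(C)=O | starting material
5 | (E)-2-(triisopropylsilyloxy)penta-1,3-diene | C=C(O[Si](C(C)C)(C(C)C)C(C)C)/C=C/C | intermediate
6 | (3R,3aR,7S,7aS)-3-[(1R,2S,5R)-menthyloxy]-3a,7-dimethyl-5-(triisopropylsilyloxy)-3a,4,7,7a-tetrahydroisobenzofuran-1(3H)-one | O=C1O[C@@H](O[C@@H]3C[C@H](C)CC[C@H]3C(C)C)[C@]2(C)CC(O[Si](C(C)C)(C(C)C)C(C)C)=C[C@H](C)[C@H]12 | intermediate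
7 | methyl (1S,2S,6R)-6-formyl-2,6-dimethyl-4-(triisopropylsilyloxy)cyclohex-3-ene-1-carboxylate | COC(=O)[C@H]1[C@@H](C)C=C(O[Si](C(C)C)(C(C)C)C(C)C)C[C@@]1(C)C=O | intermediate
8 | methyl (1S,2S,6R)-6-(hydroxymethyl)-2,6-dimethyl-4-(triisopropylsilyloxy)cyclohex-3-ene-1-carboxylate | COC(=O)[C@H]1[C@@H](C)C=C(O[Si](C(C)C)(C(C)C)C(C)C)C[C@@]1(C)CO | intermediate
9 | (3aR,7S,7aS)-3a,7-dimethyl-5-(triisopropylsilyloxy)-3a,4,7,7a-tetrahydroisobenzofuran-1(3H)-one | O=C1OC[C@]2(C)CC(O[Si](C(C)C)(C(C)C)C(C)C)=C[C@H](C)[C@H]12 | intermediate
10 | potassium enolate of 9 (C1' trigonal, C2' S, C6' R) | [K+].[O-]C1=C2[C@@H](C)C=C(O[Si](C(C)C)(C(C)C)C(C)C)C[C@@]2(C)CO1 | intermediate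
11 | (3aS,7S,7aR)-7a-hydroxy-3a,7-dimethyl-5-(triisopropylsilyloxy)-3a,4,7,7a-tetrahydroisobenzofuran-1(3H)-one | O=C1OC[C@]2(C)CC(O[Si](C(C)C)(C(C)C)C(C)C)=C[C@H](C)[C@]12O | intermediate
12 | (3aS,7S,7aR)-3a,7-dimethyl-5-(triisopropylsilyloxy)-1,3,3a,4,7,7a-hexahydroisobenzofuran-1,7a-diol (anomer mixture) | OC1OC[C@]2(C)CC(O[Si](C(C)C)(C(C)C)C(C)C)=C[C@H](C)[C@]12O | intermediate
13 | (1R,2S,6S)-1-hydroxy-6-(hydroxymethyl)-2,6-dimethyl-4-(triisopropylsilyloxy)cyclohex-3-ene-1-carbaldehyde | OC[C@]1(C)CC(O[Si](C(C)C)(C(C)C)C(C)C)=C[C@H](C)[C@]1(O)C=O | intermediate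
14 | (1R,2S,6S)-6-(hydroxymethyl)-2,6-dimethyl-1-[(E)-2-(pinacolboryl)ethenyl]-4-(triisopropylsilyloxy)cyclohex-3-en-1-ol | OC[C@]1(C)CC(O[Si](C(C)C)(C(C)C)C(C)C)=C[C@H](C)[C@]1(O)/C=C/B2OC(C)(C)C(C)(C)O2 | intermediate
15 | dimethyl 3-hydroxy-3-methylpentanedioate | COC(=O)CC(C)(O)CC(=O)OC | starting material
16 | (S)-3-hydroxy-5-methoxy-3-methyl-5-oxopentanoic acid | COC(=O)C[C@@](C)(O)CC(=O)O | intermediate
17 | methyl (3R)-3-hydroxy-3-methylglutarate ester of the CH2OH group of 14 | COC(=O)C[C@@](C)(O)CC(=O)OC[C@]1(C)CC(O[Si](C(C)C)(C(C)C)C(C)C)=C[C@H](C)[C@]1(O)/C=C/B2OC(C)(C)C(C)(C)O2 | intermediate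
18 | methyl (3R)-3-hydroxy-3-methylglutarate ester of (1R,6S)-1-hydroxy-6-(hydroxymethyl)-2,6-dimethyl-1-[(E)-2-(pinacolboryl)ethenyl]cyclohex-2-en-4-one | COC(=O)C[C@@](C)(O)CC(=O)OC[C@]1(C)CC(=O)C=C(C)[C@]1(O)/C=C/B2OC(C)(C)C(C)(C)O2 | intermediate
19 | but-2-ynoic acid | CC#CC(=O)O | starting material
20 | (Z)-3-iodobut-2-enoic acid | C/C(I)=C/C(=O)O | intermediate
21 | CNP0274837.1, (2Z,4E)-dienoic acid with (1'R,6'S) ring and (3R)-glutarate methyl ester | COC(=O)C[C@@](C)(O)CC(=O)OC[C@]1(C)CC(=O)C=C(C)[C@]1(O)/C=C/C(C)=C\C(=O)O | target

Total step count: 12. Longest linear sequence: 9 steps (steps 1, 3, 4, 5, 6, 7, 9, 10 and 12).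

Steps most likely to fail

Step 3. The cycloaddition may be too slow at the β,β-disubstituted acceptor carbon, so that polymerisation of the diene or thermal loss of the acetal competes. The fallback replaces the neutral diene by its far more nucleophilic enolate in an anionic double Michael sequence and sets out from 4 and 3. LiN(i-Pr)2 in THF at −78 °C converts 4 into the cross-conjugated lithium dienolate F1. Its CH2 terminus adds to the β-carbon of 3 anti to the menthyloxy group. The resulting lactone enolate closes onto the enone β-carbon to give the bicyclic lithium enolate F2. Silylation in the flask with TIPSOTf brings the sequence back to the route at 6.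

Step 7. The hindered lactol may stay closed so that the olefination stalls, or the Lewis acidic trivalent chromium salts may slowly cleave the silyl enol ether. The fallback goes through an alkyne and sets out from 12. Seyferth–Gilbert homologation with dimethyl (1-diazo-2-oxopropyl)phosphonate, K2CO3 and MeOH gives the ethynyl carbinol F3. Syn hydroboration with excess pinacolborane and Cp2ZrHCl (10 mol%), followed by aqueous work-up, gives the E boronate and comes back to the route at 14.

Step 10. Hydride abstraction from the hindered C2'–H may be slow, so that protodesilylation to the saturated ketone or attack of the oxidant on the alkenylboronate takes over. The fallback changes the order of events so that no boron is present during the oxidation, and sets out from 17. Suzuki–Miyaura coupling with 20 under the conditions of step 12 gives the dienoic acid silyl enol ether F4. Saegusa–Ito oxidation with Pd(OAc)2 in DMSO–MeCN at 40 °C then forms the enone and comes back to the route at 21.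

Further compounds
F1 | step 3 | lithium (E)-penta-1,3-dien-2-olate | [Li+].C=C([O-])/C=C/C
F2 | step 3 | bicyclic lithium enolate, the O-lithio analogue of 6 | [Li+].[O-]C1=C[C@H](C)[C@@H]2C(=O)O[C@@H](O[C@@H]3C[C@H](C)CC[C@H]3C(C)C)[C@]2(C)C1
F3 | step 7 | (1S,2S,6S)-1-ethynyl-6-(hydroxymethyl)-2,6-dimethyl-4-(triisopropylsilyloxy)cyclohex-3-en-1-ol | OC[C@]1(C)CC(O[Si](C(C)C)(C(C)C)C(C)C)=C[C@H](C)[C@]1(O)C#C
F4 | step 10 | (2Z,4E)-dienoic acid that still carries the C3'=C4' triisopropylsilyl enol ether | COC(=O)C[C@@](C)(O)CC(=O)OC[C@]1(C)CC(O[Si](C(C)C)(C(C)C)C(C)C)=C[C@H](C)[C@]1(O)/C=C/C(C)=C\C(=O)O
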